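With the 14-membered ring numbered from the stereocentre (C1) through the carboxyl-bearing C4 to the methyl-bearing C8 and C12, everything rests on cutting C6–C7, a CH2–CH= bond whose sp3 end lies γ to the ester carbonyl and whose sp2 end is the hydrogen-bearing terminus of the E-trisubstituted C7=C8 alkene. One intramolecular Negishi coupling closes the carbocycle there from an acyclic primary alkyl iodide/(E)-alkenyl iodide: the ester-chelated C6 zinc reagent and the stereoretentive alkenyl partner make the bond without touching C1 or the other alkenes. The precursor is assembled from (R)-limonene (C1–C3, C12–C15) by Still–Gennari (C3=C4) and Z-selective Julia–Kocienski (C11=C12) olefinations.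

Key step: step 12

Remark: C15 is the exocyclic carbon on C1 that carries the methylene group; reagents outside the compound list are taken as commercial.

Step 1
Reactants: 1 (R)-(+)-limonene
Product: 3 (4R)-4-(hexa-1,5-dien-2-yl)-1-methylcyclohex-1-ene, via limonen-10-yllithium 2 (not isolated)
Conditions: n-BuLi, TMEDA, 25 °C; then allyl bromide, THF, −78 → 0 °C
Reagents that add atoms: allyl bromide, C=CCBr
Why: Allylic lithiation of limonene occurs at the isopropenyl methyl group and the symmetrical allyllithium is alkylated by allyl bromide (allyl–allyl coupling, one product from either terminus) without touching the stereocentre; allyl is used instead of prenyl so that the new side-chain alkene is the least nucleophilic one in step 2.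

Step 2
Reactants: 3 (4R)-4-(hexa-1,5-dien-2-yl)-1-methylcyclohex-1-ene
Product: 5 (3R)-3-(hexa-1,5-dien-2-yl)-6-oxoheptanal, via 1,2-epoxide 4 (not isolated)
Conditions: mCPBA, CH2Cl2, 0 °C; then H5IO6, THF/H2O, 0 → 25 °C
Reagents that add atoms: mCPBA (3-chloroperoxybenzoic acid), O=C(OO)c1cccc(Cl)c1; water, O
Why: Prilezhaev epoxidation is fastest at the trisubstituted ring alkene, and periodic acid hydrolyses and cleaves the epoxide (glycol cleavage) to the aldehyde (future C3) and methyl ketone (future C12), the stereocentre being β to the aldehyde and γ to the ketone and therefore not epimerisable.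

Step 3
Reactants: 5 (3R)-3-(hexa-1,5-dien-2-yl)-6-oxoheptanal
Product: 6 (3R)-3-(6-methylhepta-1,5-dien-2-yl)-6-oxoheptanal
Conditions: second-generation Grubbs catalyst RuCl2(=CHPh)(PCy3)(H2IMes) (3 mol %), 2-methylbut-2-ene/CH2Cl2, 40 °C
Reagents that add atoms: 2-methylbut-2-ene, CC=C(C)C
Why: Olefin cross-metathesis of the monosubstituted terminal alkene with excess 2-methylbut-2-ene installs the dimethylvinyl terminus, while the α-branched 1,1-disubstituted alkene is too hindered to react.

Step 4
Reactants: 7 methyl 2-[bis(2,2,2-trifluoroethoxy)phosphoryl]acetate; 8 tert-butyl(2-iodoethoxy)dimethylsilane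
Product: 9 methyl 2-[bis(2,2,2-trifluoroethoxy)phosphoryl]-4-[(tert-butyldimethylsilyl)oxy]butanoate
Conditions: NaH, DMSO, 25 °C; then 8, 50 °C
Reagents that add atoms: none
Why: C-alkylation (SN2) of the sodium phosphonoacetate with the primary iodide gives the α-substituted Still–Gennari reagent carrying C5 and C6; the new centre is racemic and is destroyed in step 5.

Step 5
Reactants: 9 methyl 2-[bis(2,2,2-trifluoroethoxy)phosphoryl]-4-[(tert-butyldimethylsilyl)oxy]butanoate; 6 (3R)-3-(6-methylhepta-1,5-dien-2-yl)-6-oxoheptanal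
Product: 10 methyl (2Z,5R)-2-{2-[(tert-butyldimethylsilyl)oxy]ethyl}-5-(6-methylhepta-1,5-dien-2-yl)-8-oxonon-2-enoate
Conditions: KN(SiMe3)2, 18-crown-6, THF, −78 °C; then 6
Reagents that add atoms: none
Why: Still–Gennari variant of the Horner–Wadsworth–Emmons reaction: the electron-poor phosphonate with a dissociated potassium counter-ion eliminates rapidly from the kinetic adduct and places the ester cis to C2 (Z at C3=C4), and the aldehyde reacts in preference to the methyl ketone at −78 °C.

Step 6
Reactants: 11 pent-4-yn-1-ol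
Product: 13 (4E)-5-iodo-4-methylpent-4-en-1-ol, via alkenylalane 12 (not isolated)
Conditions: AlMe3, Cp2ZrCl2 (20 mol %), CH2Cl2, 0 → 25 °C; then iodine, THF, −30 → 0 °C
Reagents that add atoms: trimethylaluminium, C[Al](C)C; iodine, [I][I]
Why: Zirconium-catalysed carboalumination adds methyl and aluminium syn across the terminal alkyne with methyl on the internal carbon, and iodinolysis with retention gives the (E)-iodoalkene that becomes C7=C8.

Step 7
Reactants: 13 (4E)-5-iodo-4-methylpent-4-en-1-ol; 14 1-methyl-1H-tetrazole-5-thiol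
Product: 15 5-{[(4E)-5-iodo-4-methylpent-4-en-1-yl]sulfanyl}-1-methyl-1H-tetrazole
Conditions: PPh3, DIAD, THF, 0 → 25 °C
Reagents that add atoms: none
Why: Mitsunobu thioetherification, in which the acidic tetrazolethiol displaces the activated primary alcohol by SN2.

Step 8
Reactants: 15 5-{[(4E)-5-iodo-4-methylpent-4-en-1-yl]sulfanyl}-1-methyl-1H-tetrazole
Product: 16 5-{[(4E)-5-iodo-4-methylpent-4-en-1-yl]sulfonyl}-1-methyl-1H-tetrazole
Conditions: (NH4)6Mo7O24·4H2O (10 mol %), 30 % H2O2, EtOH, 0 → 25 °C
Reagents that add atoms: hydrogen peroxide, OO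
Why: Molybdate-catalysed peroxide oxidation takes the sulfide to the sulfone selectively at sulfur and leaves the trisubstituted iodoalkene intact.

Step 9
Reactants: 10 methyl (2Z,5R)-2-{2-[(tert-butyldimethylsilyl)oxy]ethyl}-5-(6-methylhepta-1,5-dien-2-yl)-8-oxonon-2-enoate; 16 5-{[(4E)-5-iodo-4-methylpent-4-en-1-yl]sulfonyl}-1-methyl-1H-tetrazole
Product: 17 methyl (2Z,5R,8Z,12E)-2-{2-[(tert-butyldimethylsilyl)oxy]ethyl}-13-iodo-8,12-dimethyl-5-(6-methylhepta-1,5-dien-2-yl)trideca-2,8,12-trienoate
Conditions: LiN(SiMe3)2 added to 10 + 16, THF, −78 → −20 °C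
Reagents that add atoms: none
Why: Julia–Kocienski olefination under Barbier conditions: 1-methyltetrazol-5-yl sulfones are known to convert methyl ketones into trisubstituted alkenes with the sulfone chain cis to the larger ketone substituent, so C10 and C13 should end up cis (Z at C11=C12) through the addition–Smiles rearrangement–elimination sequence, the ketone reacting in preference to the hindered enoate.

Step 10
Reactants: 17 methyl (2Z,5R,8Z,12E)-2-{2-[(tert-butyldimethylsilyl)oxy]ethyl}-13-iodo-8,12-dimethyl-5-(6-methylhepta-1,5-dien-2-yl)trideca-2,8,12-trienoate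
Product: 18 methyl (2Z,5R,8Z,12E)-2-(2-hydroxyethyl)-13-iodo-8,12-dimethyl-5-(6-methylhepta-1,5-dien-2-yl)trideca-2,8,12-trienoate
Conditions: HF·pyridine, pyridine, THF, 0 °C
Reagents that add atoms: none
Why: Fluoride-mediated desilylation under buffered conditions frees the primary C6 alcohol while limiting lactonisation onto the neighbouring ester; the crude alcohol is used at once.

Step 11
Reactants: 18 methyl (2Z,5R,8Z,12E)-2-(2-hydroxyethyl)-13-iodo-8,12-dimethyl-5-(6-methylhepta-1,5-dien-2-yl)trideca-2,8,12-trienoate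
Product: 19 methyl (2Z,5R,8Z,12E)-13-iodo-2-(2-iodoethyl)-8,12-dimethyl-5-(6-methylhepta-1,5-dien-2-yl)trideca-2,8,12-trienoate
Conditions: iodine, PPh3, imidazole, CH2Cl2, 0 °C
Reagents that add atoms: iodine, [I][I]
Why: Appel-type iodination, in which the alkoxyphosphonium ion is displaced by iodide (SN2) at the primary carbon.

Step 12
Reactants: 19 methyl (2Z,5R,8Z,12E)-13-iodo-2-(2-iodoethyl)-8,12-dimethyl-5-(6-methylhepta-1,5-dien-2-yl)trideca-2,8,12-trienoate
Product: 21 methyl (1Z,4R,7Z,11E)-7,11-dimethyl-4-(6-methylhepta-1,5-dien-2-yl)cyclotetradeca-1,7,11-triene-1-carboxylate, via alkylzinc iodide 20 (not isolated)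
Conditions: Zn dust (activated with BrCH2CH2Br and Me3SiCl), THF/DMA, 35 °C; then syringe-pump addition to PdCl2(dppf) (10 mol %), THF/DMA, 60 °C, 2 mM
Reagents that add atoms: none
Why: Negishi cross-coupling run intramolecularly: zinc dust inserts into the primary C(sp3)–I bond of 19 (the alkenyl C–I bond is inert to zinc dust at this temperature) to give 20, a reagent of the 3-(alkoxycarbonyl)propylzinc iodide type held as a six-membered chelate by the ester carbonyl. Zerovalent palladium, formed from PdCl2(dppf) by the zinc reagent, adds oxidatively to the (E)-alkenyl iodide with retention, the tethered alkylzinc transmetalates, and reductive elimination forms the C6–C7 bond. The closest known reaction type is the palladium-catalysed coupling of ester-bearing primary alkylzinc iodides with alkenyl iodides. The single ring formed is the 14-membered carbocycle, closed end to end through a 15-membered palladacycle that contracts on reductive elimination; no small-ring exo or endo alternative competes. No stereocentre is created: the E geometry at C7=C8 is transferred stereospecifically from the iodide, and C1 and the C3=C4 and C11=C12 geometries are spectators. The step needs chemoselective metalation at C6 and ring closure faster than oligomerisation or β-hydride elimination, which the sp3/sp2 difference of the two iodides, slow addition at high dilution, the large-bite-angle dppf ligand and the three trisubstituted alkenes that stiffen the chain should secure.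

Step 13
Reactants: 21 methyl (1Z,4R,7Z,11E)-7,11-dimethyl-4-(6-methylhepta-1,5-dien-2-yl)cyclotetradeca-1,7,11-triene-1-carboxylate
Product: 22 (1Z,4R,7Z,11E)-7,11-dimethyl-4-(6-methylhepta-1,5-dien-2-yl)cyclotetradeca-1,7,11-triene-1-carboxylic acid
Conditions: LiOH, THF/MeOH/H2O, 45 °C; then 1 M HCl
Reagents that add atoms: lithium hydroxide, [Li+].[OH-]
Why: Saponification (acyl–oxygen cleavage by hydroxide) and acidification give the acid; no addition–elimination path to alkene isomerisation is expected, so the Z geometry at C3=C4 and the remote stereocentre should be retained.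

Compound list
1 | (R)-(+)-limonene, (4R)-1-methyl-4-(prop-1-en-2-yl)cyclohex-1-ene | CC1=CC[C@@H](CC1)C(C)=C | starting material
2 | limonen-10-yllithium, {2-[(1R)-4-methylcyclohex-3-en-1-yl]prop-2-en-1-yl}lithium | CC1=CC[C@@H](CC1)C(=C)C[Li] | intermediate
3 | (4R)-4-(hexa-1,5-dien-2-yl)-1-methylcyclohex-1-ene | CC1=CC[C@@H](CC1)C(=C)CCC=C | intermediate
4 | (4R)-4-(hexa-1,5-dien-2-yl)-1-methyl-7-oxabicyclo[4.1.0]heptane (1,2-epoxide, cis/trans mixture at the epoxide carbons) | CC12CC[C@H](CC1O2)C(=C)CCC=C | intermediate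
5 | (3R)-3-(hexa-1,5-dien-2-yl)-6-oxoheptanal | C=CCCC(=C)[C@@H](CC=O)CCC(C)=O | intermediate
6 | (3R)-3-(6-methylhepta-1,5-dien-2-yl)-6-oxoheptanal | C=C(CCC=C(C)C)[C@@H](CC=O)CCC(C)=O | intermediate
7 | methyl 2-[bis(2,2,2-trifluoroethoxy)phosphoryl]acetate | COC(=O)CP(=O)(OCC(F)(F)F)OCC(F)(F)F | starting material
8 | tert-butyl(2-iodoethoxy)dimethylsilane | CC(C)(C)[Si](C)(C)OCCI | starting material
9 | methyl 2-[bis(2,2,2-trifluoroethoxy)phosphoryl]-4-[(tert-butyldimethylsilyl)oxy]butanoate (racemic) | COC(=O)C(CCO[Si](C)(C)C(C)(C)C)P(=O)(OCC(F)(F)F)OCC(F)(F)F | intermediate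
10 | methyl (2Z,5R)-2-{2-[(tert-butyldimethylsilyl)oxy]ethyl}-5-(6-methylhepta-1,5-dien-2-yl)-8-oxonon-2-enoate | C=C(CCC=C(C)C)[C@@H](C/C=C(\C(=O)OC)CCO[Si](C)(C)C(C)(C)C)CCC(C)=O | intermediate
11 | pent-4-yn-1-ol | C#CCCCO | starting material
12 | alkenylalane, dimethyl{(1E)-5-[(dimethylalumanyl)oxy]-2-methylpent-1-en-1-yl}alumane | C[Al](C)OCCC/C(C)=C/[Al](C)C | intermediate
13 | (4E)-5-iodo-4-methylpent-4-en-1-ol | OCCC/C(C)=C/I | intermediate
14 | 1-methyl-1H-tetrazole-5-thiol | Cn1nnnc1S | starting material
15 | 5-{[(4E)-5-iodo-4-methylpent-4-en-1-yl]sulfanyl}-1-methyl-1H-tetrazole | Cn1nnnc1SCCC/C(C)=C/I | intermediate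
16 | 5-{[(4E)-5-iodo-4-methylpent-4-en-1-yl]sulfonyl}-1-methyl-1H-tetrazole | Cn1nnnc1S(=O)(=O)CCC/C(C)=C/I | intermediate
17 | methyl (2Z,5R,8Z,12E)-2-{2-[(tert-butyldimethylsilyl)oxy]ethyl}-13-iodo-8,12-dimethyl-5-(6-methylhepta-1,5-dien-2-yl)trideca-2,8,12-trienoate | C=C(CCC=C(C)C)[C@@H](C/C=C(\C(=O)OC)CCO[Si](C)(C)C(C)(C)C)CC/C(=C\CC/C(=C/I)C)C | intermediate
18 | methyl (2Z,5R,8Z,12E)-2-(2-hydroxyethyl)-13-iodo-8,12-dimethyl-5-(6-methylhepta-1,5-dien-2-yl)trideca-2,8,12-trienoate | C=C(CCC=C(C)C)[C@@H](C/C=C(\C(=O)OC)CCO)CC/C(=C\CC/C(=C/I)C)C | intermediate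
19 | methyl (2Z,5R,8Z,12E)-13-iodo-2-(2-iodoethyl)-8,12-dimethyl-5-(6-methylhepta-1,5-dien-2-yl)trideca-2,8,12-trienoate | C=C(CCC=C(C)C)[C@@H](C/C=C(\C(=O)OC)CCI)CC/C(=C\CC/C(=C/I)C)C | intermediate
20 | alkylzinc iodide, methyl (2Z,5R,8Z,12E)-13-iodo-2-[2-(iodozincio)ethyl]-8,12-dimethyl-5-(6-methylhepta-1,5-dien-2-yl)trideca-2,8,12-trienoate | C=C(CCC=C(C)C)[C@@H](C/C=C(\C(=O)OC)CC[Zn]I)CC/C(=C\CC/C(=C/I)C)C | intermediate
21 | methyl (1Z,4R,7Z,11E)-7,11-dimethyl-4-(6-methylhepta-1,5-dien-2-yl)cyclotetradeca-1,7,11-triene-1-carboxylate | C=C(CCC=C(C)C)[C@H]1C/C=C(\C(=O)OC)CC/C=C(\C)CC/C=C(/C)CC1 | intermediate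
22 | (1Z,4R,7Z,11E)-7,11-dimethyl-4-(6-methylhepta-1,5-dien-2-yl)cyclotetradeca-1,7,11-triene-1-carboxylic acid (CNP0269207.1) | C=C(CCC=C(C)C)[C@H]1C/C=C(\C(=O)O)CC/C=C(\C)CC/C=C(/C)CC1 | target

Total step count: 13.
Longest linear sequence: 9 steps (steps 1, 2, 3, 5, 9, 10, 11, 12, 13, from (R)-limonene).

Steps most likely to fail

Step 12. Zinc insertion may stall or the zinc reagent may be protonated before it couples, and at the palladium stage intermolecular coupling to oligomers or β-hydride elimination of the alkylpalladium may outrun ring closure. The fallback sets out from 19 and comes back at 21, closing the same C6–C7 bond with boron instead of zinc. The C(sp3)–I bond of 19 is borylated with B2pin2 under copper catalysis (CuI, PPh3, LiOMe, DMF, 25 °C), conditions expected to spare the alkenyl iodide at this temperature, to give the pinacol boronate F1. KHF2 in MeOH/H2O converts it into the potassium alkyltrifluoroborate F2. A Suzuki–Miyaura macrocyclisation (PdCl2(dppf), Cs2CO3, THF/H2O, 80 °C, high dilution) then gives 21; the trifluoroborate releases the active boron species slowly, which keeps its stationary concentration low, and any ester hydrolysis under these conditions only anticipates step 13.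

Step 9. The addition–Smiles sequence may lose its Z preference with this dialkyl ketone, or enolisation of the ketone and conjugate addition to the enoate may consume the sulfone anion. The fallback sets out from 13 (and uses 10) and comes back at 17, replacing kinetic selectivity by separation and stereospecific elimination (Horner–Wittig). Alcohol 13 is iodinated (iodine, PPh3, imidazole) to (E)-1,5-diiodo-2-methylpent-1-ene F3, whose sp3 iodide alkylates NaP(O)Ph2 (from Ph2P(O)H and NaH, THF; Michaelis–Becker) to give the phosphine oxide F4. Deprotonation with LiN(i-Pr)2 (THF, −78 °C; an amide base spares the alkenyl iodide) and addition to ketone 10 gives diastereomeric adducts, from which the β-hydroxy phosphine oxide F5 (8R,9S as drawn; its 8S,9R isomer behaves alike) is separated by chromatography. NaH in DMF then triggers stereospecific syn-elimination to 17; the other diastereomer pair would give the E isomer and is set aside.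

Step 10. The liberated γ-hydroxy ester may lactonise onto the ester with loss of methanol, which removes material as the α-alkylidene butyrolactone. The fallback sets out from 17 and comes back at 19 without ever freeing the hydroxyl. Ph3PBr2 (CH2Cl2, 0 → 25 °C) converts the silyl ether directly into the primary bromide F6, and Finkelstein exchange (NaI, acetone, 50 °C) gives 19.

Further compounds
F1 | step 12 | methyl (2Z,5R,8Z,12E)-13-iodo-8,12-dimethyl-5-(6-methylhepta-1,5-dien-2-yl)-2-[2-(4,4,5,5-tetramethyl-1,3,2-dioxaborolan-2-yl)ethyl]trideca-2,8,12-trienoate | C=C(CCC=C(C)C)[C@@H](C/C=C(\C(=O)OC)CCB1OC(C)(C)C(C)(C)O1)CC/C(=C\CC/C(=C/I)C)C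
F2 | step 12 | potassium trifluoro{2-[(1Z,4R,7Z,11E)-12-iodo-1-(methoxycarbonyl)-7,11-dimethyl-4-(6-methylhepta-1,5-dien-2-yl)dodeca-1,7,11-trien-1-yl]ethyl}borate | C=C(CCC=C(C)C)[C@@H](C/C=C(\C(=O)OC)CC[B-](F)(F)F)CC/C(=C\CC/C(=C/I)C)C.[K+]
F3 | step 9 | (1E)-1,5-diiodo-2-methylpent-1-ene | ICCC/C(C)=C/I
F4 | step 9 | [(4E)-5-iodo-4-methylpent-4-en-1-yl]diphenylphosphine oxide | O=P(CCC/C(C)=C/I)(c1ccccc1)c1ccccc1
F5 | step 9 | methyl (2Z,5R,8R,9S,12E)-2-{2-[(tert-butyldimethylsilyl)oxy]ethyl}-9-(diphenylphosphoryl)-8-hydroxy-13-iodo-8,12-dimethyl-5-(6-methylhepta-1,5-dien-2-yl)trideca-2,12-dienoate | C=C(CCC=C(C)C)[C@@H](C/C=C(\C(=O)OC)CCO[Si](C)(C)C(C)(C)C)CC[C@@](C)(O)[C@@H](P(=O)(c1ccccc1)c1ccccc1)CC/C(C)=C/I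
F6 | step 10 | methyl (2Z,5R,8Z,12E)-2-(2-bromoethyl)-13-iodo-8,12-dimethyl-5-(6-methylhepta-1,5-dien-2-yl)trideca-2,8,12-trienoate | C=C(CCC=C(C)C)[C@@H](C/C=C(\C(=O)OC)CCBr)CC/C(=C\CC/C(=C/I)C)C
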